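The number to carry through this flask is 0.236 mM: the [J] at which E goes equally fast to links and to rings, our crossing level, which is the selectivity factor written as a concentration.

E 0.50 mM; J 0.550 mM; Z 0.100 mM; time 12 s

    E + J → E.J (k1 = 1.1 × 10⁵ /M/s)
    E + J → Q, rate k2*[E] as long as [J] is above zero (k2 = 26 /s)
    J + Z → J.Z (k3 = 1300 /M/s)

- which holds at 12 s: what has brought the reaction to rest, or that it has not come to rest (J has run out first / all of E has reacted / it is still moving)
- conversion of E at 12 s
- amount of E.J at 12 s, in percent of the E charged
- amount of Q at 12 s, in percent of the E charged

- the reaction counts as stopped when no species that holds the E changes by six tenths of a point or more over the second half of the time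
- run time (flask): 12 s

Each E takes one J by either step, and at any moment the share of E going to Q is the crossing level over the crossing level plus [J]. E lasts about 0.0385 s or less, while the half-life of J by step 3, with the charges held, is 5.3 s; because that is much longer, we leave Z out while E lives. So we reckon that in this flask [J] falls from 0.550 mM to 0.0500 mM while E lives.

The bench rule is to use the mean [J], taken over the E consumed and not over the clock. That mean is 0.300 mM, which gives a ring share of 44.1 %. But the share bends, from 30.0 % at the start to 82.5 % at the end. Summed over the fall of [J], it is the crossing level over [E] charged, times the logarithm of (crossing level + 0.550 mM) over (crossing level + 0.0500 mM), or 47.8 %. The mean therefore costs 3.7 percentage points. Both reckonings stand on J outlasting E, so with Z left out their border is a J to E ratio of one, and this flask stands at 1.10. We commit to a conversion of 100 % at 12 s, with 47.8 % as Q and 52.2 % as E.J.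

The forecast gave all of E has reacted, a conversion of 100 %, 52.1 % of E.J and 47.9 % of Q, holding that “J does not run out first”.

The simulation gives all of E has reacted, a conversion of 100 %, 52.2 % of E.J and 47.8 % of Q, which is 3.7 points above the mean rule. In the neighbouring flask, the same flask with 0.12 mM of E, we reckon that [J] falls from 0.550 mM to 0.430 mM while E lives, and the share bends less than in the first flask, from 30.0 % to 35.4 %. Its mean [J] of 0.490 mM with the same crossing level gives 32.5 %. The neighbouring flask holds 32.7 % of Q and 67.3 % of E.J at 12.0 s.

The numbers of this flask belong to no real substance; what happens was integrated by code.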